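**Retrosynthetic overview**
1. Target ⇐ 11‑chloro precursor: the isopropenyl group is unmasked last by E2 loss of HCl, and C10–H is set just before by conjugate reduction of a Δ1(10)‑en‑2‑one.
2. Key disconnection: both C–O bonds (C8–O, C9–O) come from one α‑face syn‑dioxygenation of the γ,δ‑olefin of a 1(10),8‑dien‑2‑one, with O9 acylated (senecioate) in the same flask and O8 acetylated afterwards.
3. Dienone ⇐ tricyclic cyclobutane enone: HCl opens the C9–C11 bond (this gives the masked side chain) and DDQ dehydrogenates in the same pot.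
4. Tricyclic enone ⇐ Robinson annulation of 3‑methylnopinone with (E)‑pent‑3‑en‑2‑one (sets C4, C5); 3‑methylnopinone ⇐ (+)‑nopinone + MeI.
5. Ring order: ring B is bought as the pinane six‑membered ring, ring A is annulated onto it, and the cyclobutane is opened afterwards.

Convention: eremophilane numbering (decalin C1–C10, ketone C2, methyls on C4 and C5, side chain C11–C13 on C7); β is the face of the C5 methyl. (1R,5S)‑(+)‑Nopinone, the ozonolysis product of (−)‑β‑pinene, is taken as commercial.

**Step 1**
Reactants: 1 (1R,5S)-(+)-nopinone; 2 iodomethane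
Product: 3 (1R,3S,5S)-3,6,6-trimethylbicyclo[3.1.1]heptan-2-one
Conditions: LiN(i-Pr)2, THF, −78 °C; then MeI, −78 → 0 °C
Reagents that add atoms: iodomethane CI
Why: Kinetic lithium enolate alkylation; only C3 can enolise (C1 is a cyclobutane bridgehead) and MeI enters anti to the CMe2 bridge, but this centre is re‑enolised in step 2, so its configuration is not carried forward.

**Step 2**
Reactants: 3 (1R,3S,5S)-3,6,6-trimethylbicyclo[3.1.1]heptan-2-one; 4 (E)-pent-3-en-2-one
Product: 6 (4S,5R,7R,9R)-9,11-cycloeremophil-1(10)-en-2-one, via Michael adduct diketone 5 (not isolated)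
Conditions: NaH, 1,4-dioxane, 80 °C; then 4, 10 → 25 °C; then KOH (0.2 equiv), MeOH, 60 °C
Reagents that add atoms: (E)-pent-3-en-2-one C/C=C/C(C)=O
Why: Robinson annulation (Michael addition, then aldol condensation); the enolate is attacked anti to the CMe2 bridge, so the C5 methyl ends syn to the bridge (cis to the future C7 side chain), and a chelated Michael transition state in dioxane gives the cis‑4,5‑dimethyl relation, as 2‑methylcyclohexanone does with this enone in non‑dissociating solvent.

**Step 3**
Reactants: 6 (4S,5R,7R,9R)-9,11-cycloeremophil-1(10)-en-2-one; 7 hydrogen chloride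
Product: 9 (4S,5R,7S)-11-chloroeremophila-1(10),8-dien-2-one, via 11-chloro enone 8 (not isolated)
Conditions: HCl (g), 1,4-dioxane, 0 → 20 °C; then DDQ (1.05 equiv), 20 °C, 30 min
Reagents that add atoms: hydrogen chloride Cl
Why: Acid‑induced heterolysis of the cyclobutane bond C9–C11 (vinylogous to the protonated enone) gives the tertiary chloride, and the acid‑generated linear dienol is dehydrogenated at C8 by DDQ (acid‑mediated quinone dehydrogenation of an enone to the linear dienone); C4, C5 and C7 are not touched, and near‑stoichiometric DDQ with a short reaction time limits enolisation towards C7.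

**Step 4**
Reactants: 9 (4S,5R,7S)-11-chloroeremophila-1(10),8-dien-2-one; 10 N-methylmorpholine N-oxide; 11 diphenylborinic acid; 12 3-methylbut-2-enoyl chloride
Product: 15 (4S,5R,7S,8R,9S)-11-chloro-8-hydroxy-9-(3-methylbut-2-enoyloxy)eremophil-1(10)-en-2-one, via borinate salt 13 (not isolated), via 8-O-diphenylboryl 9-senecioate 14 (not isolated)
Conditions: OsO4 (2 mol%), NMO (1.1 equiv), Ph2BOH (1.1 equiv), 4 Å MS, CH2Cl2, 0 → 25 °C; then 12 (1.1 equiv), −20 °C; aq. NaHCO3 work-up
Reagents that add atoms: N-methylmorpholine N-oxide C[N+]1([O-])CCOCC1; diphenylborinic acid OB(c1ccccc1)c1ccccc1 (its hydroxyl oxygen, restored by water on work-up); 3-methylbut-2-enoyl chloride CC(C)=CC(Cl)=O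
Why: Proposed new method: OsO4 adds [3+2] to the γ,δ‑olefin from the α face (the β face is blocked by the axial C5 methyl and the C7 side chain, the bias steroidal 4,6‑dien‑3‑ones show), but under water‑free conditions the hexavalent osmium glycolate is turned over by diphenylborinic acid instead of water, so the cis‑diol leaves osmium as the tetracoordinate borinate 13 (counter‑ion from the spent N‑oxide), and this ate complex is acylated once, at the unhindered allylic O9 and not at the neopentyl‑like O8, which forms both C–O bonds, sets C8 and C9 and differentiates the two oxygens in one flask; the closest known reaction types are the boronic‑acid‑intercepted osmium‑catalysed dihydroxylation and the borinic‑acid‑catalysed regioselective monoacylation of cis‑1,2‑diols.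

**Step 5**
Reactants: 15 (4S,5R,7S,8R,9S)-11-chloro-8-hydroxy-9-(3-methylbut-2-enoyloxy)eremophil-1(10)-en-2-one; 16 acetic anhydride
Product: 17 (4S,5R,7S,8R,9S)-8-acetoxy-11-chloro-9-(3-methylbut-2-enoyloxy)eremophil-1(10)-en-2-one
Conditions: Ac2O, DMAP (cat.), pyridine, CH2Cl2, 0 → 25 °C
Reagents that add atoms: acetic anhydride CC(=O)OC(C)=O
Why: DMAP‑catalysed acylation of the remaining hindered 8‑OH with the small acetyl donor; under these weakly basic, cold conditions the 9‑senecioate should not migrate, and no stereocentre is touched.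

**Step 6**
Reactants: 17 (4S,5R,7S,8R,9S)-8-acetoxy-11-chloro-9-(3-methylbut-2-enoyloxy)eremophil-1(10)-en-2-one
Product: 18 (4S,5R,7S,8R,9S,10S)-8-acetoxy-11-chloro-9-(3-methylbut-2-enoyloxy)eremophilan-2-one
Conditions: [(Ph3P)CuH]6 (0.5 equiv), H2O (2 equiv), PhMe, 25 °C
Reagents that add atoms: none
Why: Copper hydride conjugate reduction; hydride adds to C10 axially, cis to the C5 methyl and anti to the α C9 ester (the usual cis‑fused outcome of conjugate addition to 5‑methyl‑Δ1(10)‑octal‑2‑ones), which sets 10β‑H and relieves the C5/C7 syn strain of the enone, while the β,β‑disubstituted senecioate and the tertiary chloride are left alone.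

**Step 7**
Reactants: 18 (4S,5R,7S,8R,9S,10S)-8-acetoxy-11-chloro-9-(3-methylbut-2-enoyloxy)eremophilan-2-one
Product: 19 (4S,5R,7R,8R,9S,10S)-8-acetoxy-9-(3-methylbut-2-enoyloxy)eremophil-11-en-2-one
Conditions: DBU (5 equiv), PhMe, 90 °C
Reagents that add atoms: none
Why: E2 dehydrochlorination with a bulky amidine base takes one of the six exposed methyl hydrogens in preference to the hindered C7–H (Hofmann‑type regioselectivity), and the non‑ionising medium avoids a C11 cation that the neighbouring C8 acetate could trap; no stereocentre changes.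

**Compound list**
1 | (1R,5S)-(+)-nopinone, (1R,5S)-6,6-dimethylbicyclo[3.1.1]heptan-2-one | CC1(C)[C@H]2CCC(=O)[C@@H]1C2 | starting material
2 | iodomethane | CI | starting material
3 | (1R,3S,5S)-3,6,6-trimethylbicyclo[3.1.1]heptan-2-one (trans-3-methylnopinone, methyl anti to the CMe2 bridge) | CC1(C)[C@H]2C[C@H](C)C(=O)[C@@H]1C2 | intermediate
4 | (E)-pent-3-en-2-one | C/C=C/C(C)=O | starting material
5 | (1R,3R,5R)-3,6,6-trimethyl-3-[(2S)-4-oxopentan-2-yl]bicyclo[3.1.1]heptan-2-one (Michael adduct, 3-methyl syn to the CMe2 bridge) | CC1(C)[C@H]2C[C@](C)([C@@H](C)CC(C)=O)C(=O)[C@@H]1C2 | intermediate (not isolated)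
6 | (4S,5R,7R,9R)-9,11-cycloeremophil-1(10)-en-2-one (tricyclic enone; CMe2 bridge between C7 and C9 on the β face, 4β,5β-dimethyl) | CC1(C)[C@H]2C[C@@]3(C)C(=CC(=O)C[C@@H]3C)[C@@H]1C2 | intermediate
7 | hydrogen chloride | Cl | starting material
8 | (4S,5R,7R)-11-chloroeremophil-1(10)-en-2-one | CC(C)(Cl)[C@H]1C[C@@]2(C)C(=CC(=O)C[C@@H]2C)CC1 | intermediate (not isolated)
9 | (4S,5R,7S)-11-chloroeremophila-1(10),8-dien-2-one | CC(C)(Cl)[C@H]1C[C@@]2(C)C(=CC(=O)C[C@@H]2C)C=C1 | intermediate
10 | N-methylmorpholine N-oxide | C[N+]1([O-])CCOCC1 | starting material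
11 | diphenylborinic acid | OB(c1ccccc1)c1ccccc1 | starting material
12 | 3-methylbut-2-enoyl chloride (senecioyl chloride) | CC(C)=CC(Cl)=O | starting material
13 | N-methylmorpholinium diphenylborinate of the 8α,9α-diol derived from 9 (boron bridges O8 and O9) | CC(C)(Cl)[C@H]1C[C@@]2(C)C(=CC(=O)C[C@@H]2C)[C@@H]3O[B-](c4ccccc4)(c4ccccc4)O[C@H]13.C[NH+]1CCOCC1 | intermediate (not isolated)
14 | 8-O-diphenylboryl derivative of 15 (9α-senecioate, 8α-O–BPh2) | CC(C)(Cl)[C@H]1C[C@@]2(C)C(=CC(=O)C[C@@H]2C)[C@H](OC(=O)C=C(C)C)[C@@H]1OB(c1ccccc1)c1ccccc1 | intermediate (not isolated)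
15 | (4S,5R,7S,8R,9S)-11-chloro-8-hydroxy-9-(3-methylbut-2-enoyloxy)eremophil-1(10)-en-2-one (8α-OH, 9α-ester) | CC(C)(Cl)[C@H]1C[C@@]2(C)C(=CC(=O)C[C@@H]2C)[C@H](OC(=O)C=C(C)C)[C@@H]1O | intermediate
16 | acetic anhydride | CC(=O)OC(C)=O | starting material
17 | (4S,5R,7S,8R,9S)-8-acetoxy-11-chloro-9-(3-methylbut-2-enoyloxy)eremophil-1(10)-en-2-one | CC(C)(Cl)[C@H]1C[C@@]2(C)C(=CC(=O)C[C@@H]2C)[C@H](OC(=O)C=C(C)C)[C@@H]1OC(C)=O | intermediate
18 | (4S,5R,7S,8R,9S,10S)-8-acetoxy-11-chloro-9-(3-methylbut-2-enoyloxy)eremophilan-2-one (cis-fused, 10β-H) | CC(C)(Cl)[C@H]1C[C@@]2(C)[C@H](CC(=O)C[C@@H]2C)[C@H](OC(=O)C=C(C)C)[C@@H]1OC(C)=O | intermediate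
19 | (4S,5R,7R,8R,9S,10S)-8-acetoxy-9-(3-methylbut-2-enoyloxy)eremophil-11-en-2-one, [(1S,2R,3R,4aR,5S,8aS)-2-acetoxy-4a,5-dimethyl-7-oxo-3-(prop-1-en-2-yl)decahydronaphthalen-1-yl] 3-methylbut-2-enoate | C=C(C)[C@H]1C[C@@]2(C)[C@H](CC(=O)C[C@@H]2C)[C@H](OC(=O)C=C(C)C)[C@@H]1OC(C)=O | target

**Totals**
Total steps: 7. Longest linear sequence: 7 steps (1 → 19).

**Three steps most likely to fail**

Step 2 (annulation). The hindered, fully substituted enolate may add poorly to the β‑substituted enone, or the C4 epimer may form. The fallback replaces the basic enolate by Lewis‑acid chemistry. It sets out from 3: LiN(i-Pr)2 then Me3SiCl gives the trimethylsilyl enol ether of 3, 3,6,6-trimethyl-2-(trimethylsilyloxy)bicyclo[3.1.1]hept-2-ene F1 (bridgeheads as in 1). A TiCl4‑mediated Mukaiyama–Michael addition of F1 to 4 (CH2Cl2, −78 °C, open transition state, attack again anti to the bridge) gives diketone 5, which is now isolated and freed of any C4 epimer. KOH/MeOH aldol condensation then returns to the route at 6.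

Step 4 (the proposed osmium/borinic acid syn‑oxyacylation). The borinic acid may be oxidised by the N‑oxide, may fail to turn over the osmium glycolate, or the acyl chloride may react with residual oxidant. The fallback uses known chemistry and sets out from 9: Upjohn dihydroxylation (OsO4 cat., NMO, acetone–water, 20 °C) gives the α‑face diol (4S,5R,7S,8R,9S)-11-chloro-8,9-dihydroxyeremophil-1(10)-en-2-one F2. Sterically controlled monoacylation of F2 with 12 (1.05 equiv, pyridine, cat. DMAP, CH2Cl2, −20 °C) at the unhindered allylic 9‑OH returns to the route at 15.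

Step 7 (late elimination). The tetrasubstituted isopropylidene isomer may form, or the reaction may stall with a tertiary chloride; any isopropylidene isomer is removed on AgNO3‑impregnated silica. The fallback changes from ionic elimination to radical desaturation and sets out from 18. The tris(trimethylsilyl)silyl radical, generated from (Me3Si)3SiH with the photocatalyst 4CzIPN under blue light, abstracts the chlorine atom. The cobaloxime Co(dmgH)2(py)Cl then removes a methyl hydrogen atom from the tertiary C11 radical, with no cation and no base. This returns to the route at 19 and makes no new compound (F0).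

**Further compounds**
F1 | step 2 | 3,6,6-trimethyl-2-(trimethylsilyloxy)bicyclo[3.1.1]hept-2-ene (silyl enol ether of 3) | CC1(C)[C@H]2CC(C)=C(O[Si](C)(C)C)[C@@H]1C2
F2 | step 4 | (4S,5R,7S,8R,9S)-11-chloro-8,9-dihydroxyeremophil-1(10)-en-2-one | CC(C)(Cl)[C@H]1C[C@@]2(C)C(=CC(=O)C[C@@H]2C)[C@H](O)[C@@H]1O
F0 | step 7 | none | none
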